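Our vessel is closed, stirred and isothermal, and the ochre run is this same flask of starting material, followed so far. We want to know when its open dimer tops out, and how high.

ochre run (percent of the starting material charged)

| time / min | open dimer / % | ring / % |
|---|---|---|
| 5.00 | 22.1 | 12.1 |
| 6.00 | 22.2 | 14.9 |
| 10.0 | 27.6 | 17.3 |
| 12.0 | 31.0 | 14.9 |
| 15.0 | 33.7 | 12.1 |
| 20.0 | 33.6 | 14.5 |
| 30.0 | 32.0 | 7.8 |

(readings scatter by 1 percentage point)

| flask | starting material | remark | time |
|---|---|---|---|
| ochre | 1.5 M | the very flask that is asked about, followed so far |  |
| flask | 1.5 M |  | 2.5 h |

- when, up to 2.5 h, the flask holds most open dimer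
- the amount of open dimer, in percent of the starting material charged, at that time

We begin with the first two readings of the ochre run. We take the open dimer summed over the ring summed, and divide by the charge of starting material. This gives the early split per unit of charge, 1.09 L mol⁻¹, a selectivity factor read from the readings. Suppose open dimer takes two starting material at each turn and ring takes one. The early split then grows in step with the charge, so in this flask, charged with 1.5 M, it is 1.64, and open dimer holds about 62.1% of what these two early products hold, as a reading.

Next we need the top. The open dimer reads 33.7%, 33.6% and 32.0% at 15.0 min, 20.0 min and 30.0 min, so we place the top near 20.0 min. Our weak link would be trusting the 33.7% alone, since one reading scatters by 1 percentage point. We reforge it by taking the mean of the 3 readings, 33.1%.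

The forecast, “I therefore expect a broad maximum”, gives 0.33 h and 34%, higher than our mean.

    starting material → ring (k = 7.50 × 10⁻⁴ s⁻¹)
    2 starting material ⇌ open dimer (K = 2.40 L mol⁻¹, k = 4.20 × 10⁻⁴ L mol⁻¹ s⁻¹)
    ring → over-reaction product (k = 0.00150 s⁻¹)
    starting material + ring → side product (k = 5.00 × 10⁻⁴ L mol⁻¹ s⁻¹)

The flask holds most open dimer at 0.332 h, with 32.9%. The top is flat, with 32.5% at 0.266 h and 32.5% at 0.415 h. For the neighbour flask charged with 0.60 M, the same early split per unit of charge gives 0.656, so open dimer's share is 39.6%. Scaling this flask's height by the two early shares gives a rough estimate of 21.0%, and the neighbour flask's own top stands at 18.2%.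

The numbers in the tables are simulated with made-up constants.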